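At 8.00 d the noon run read 1.39 isomer of the product per target, and the autumn run read 0.323.

| setting | noon | autumn | flask |
|---|---|---|---|
| starting material | 0.070 M | 0.28 M | 0.14 M |
| other conformer | 0.14 M | 0.14 M | 0.140 M |
| protic impurity | 0.042 M | 0.042 M | 0.0420 M |
| remark | run made earlier | run made earlier |  |
| time |  |  | 12 d |

| run | time / d | isomer of the product / % | target / % |
|---|---|---|---|
| noon | 0.500 | 16.2 | 12.5 |
| noon | 1.25 | 27.6 | 17.5 |
| noon | 2.50 | 33.5 | 20.0 |
| noon | 4.00 | 36.1 | 23.2 |
| noon | 6.00 | 37.2 | 24.1 |
| noon | 8.00 | 36.0 | 25.9 |
| autumn | 0.625 | 10.2 | 25.1 |
| autumn | 1.04 | 11.7 | 34.6 |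
| autumn | 1.67 | 15.3 | 39.1 |
| autumn | 2.50 | 17.0 | 44.3 |
| autumn | 4.00 | 18.4 | 48.4 |
| autumn | 8.00 | 17.7 | 54.8 |

(each reading ± 1 percentage point)

- the numbers in the tables scatter with a standard deviation of 1 percentage point

- ratio of isomer of the product to target at 20 min
- ratio of isomer of the product to target at 12 d

I turned the settings one at a time, starting with the starting material. If each product grew from its own charge, the ratio would follow the charge odds, the fraction of other conformer over the fraction of starting material. Those odds were 2.00 at noon and 0.500 in autumn, a fall by a factor of 4.00, and the ratio read at 8.00 d fell by a factor of 4.30. So I divided: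

noon: 0.648 at 0.500 d, 0.695 at 8.00 d

autumn: 0.813 at 0.625 d, 0.646 at 8.00 d

Their mean, 0.700, is my selectivity factor s: the ratio of isomer of the product to target divided by the charge odds.

Time came next. It would move s if one product ran ahead of the other, yet the noon value rose and the autumn value fell, and that first autumn reading of 10.2% carries a scatter of 1 point. I therefore carried s to both asked times, though 20 min lies before the first reading and 12 d past the last.

The protic impurity and the other conformer were not turned: both runs and the flask hold 0.0420 M and 0.140 M, so s stands for those two charges.

For the flask the odds are 1.00, so: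

ratio = s × odds = 0.700 at both times

The forecast gave 0.52 and 0.63, holding that “Target scales with starting material, with no offset”.

The flask gave 0.687 at 20 min and 0.706 at 12 d, so its s was 0.687 and 0.706.

    starting material ⇌ other conformer (K = 1.10, k = 0.00120 /h)
    starting material → target (k = 0.0450 /h)
    other conformer → isomer of the product (k = 0.0310 /h)
    other conformer ⇌ third conformer (K = 0.580, k = 0.0720 /h)
    third conformer → third product (k = 0.0650 /h)
    starting material + protic impurity → quenched substrate (k = 0.460 /M/h)
    starting material ⇌ dormant form (K = 1.00, k = 0.0220 /h)

In percent of the starting material and other conformer together charged, the flask held 7.14% starting material and 10.5% other conformer at 1.20 d, with target at 26.3% and isomer of the product at 20.1%. By 6.00 d the other conformer was down to 0.0960% and the isomer of the product stood at 27.7%, while target went on from 37.4% to 39.4% at 12.0 d as the dormant form fell from 1.96% to 0.261%.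

In a neighbour flask with 0.035 M of starting material, the other charges as in the flask, the odds become 4.00, so s gives 2.80. That neighbour flask computed 2.75 at 20 min and 2.87 at 12 d.

Readings and results come from a simulation on assumed constants; the scatter is artificial.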